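The numbers in the tables are simulated on assumed constants; scatter was added.

Late in the delta run, which is the flask asked about, target and electrophile no longer add up to the charge. At 150 min they read 44.2% and 15.1%, so a share of 40.7% stands in something you cannot read. Call this unseen share divided by the target the parting ratio, 0.921.

common to all: electrophile 20 mM; temperature 110 °C

| charge | nucleophile | free base | remark | time |
|---|---|---|---|---|
| delta | 24 mM | 20 mM | the very flask that is asked about, followed so far |  |
| epsilon | 24 mM | 13 mM | run made earlier |  |
| flask | 24.0 mM | 20.0 mM |  | 2.5 h |

| run | time / min | target / % | electrophile / % |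
|---|---|---|---|
| delta | 30.0 | 37.8 | 33.3 |
| delta | 60.0 | 40.8 | 24.1 |
| delta | 90.0 | 42.4 | 20.2 |
| delta | 120 | 44.1 | 17.2 |
| delta | 150 | 44.2 | 15.1 |
| epsilon | 0.667 | 6.6 | 93.1 |
| epsilon | 2.00 | 16.6 | 82.5 |
| epsilon | 4.00 | 24.9 | 71.4 |
| epsilon | 6.00 | 29.3 | 64.0 |
| epsilon | 8.00 | 31.8 | 57.8 |

(readings scatter by 0.3 percentage points)

- north-west: at 2.5 h add free base, 100% of the amount charged, then wait 2.5 h
- south-west: change nothing and wait 2.5 h more
- north: at 2.5 h add free base, 50.0% of the amount charged, then wait 2.5 h
- east: at 2.5 h take out 90% of the target then present, then wait 2.5 h
- south-east: at 2.5 h raise the temperature by 20 K, then wait 2.5 h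

- target, in percent of the electrophile first charged, at 2.5 h
- the option that brings most further target ("none" if no option brings more than 2 percentage points) (north-west / south-west / north / east / south-east / none)
- target present, with what was taken out counted in, in percent of the electrophile first charged, after north
- target present, with what was taken out counted in, in percent of the electrophile first charged, after east

- target taken out counts as made
- additions bring no volume worth counting
- the earlier runs do not show what temperature does; that part of a forecast is a guess

Now hold delta against epsilon, its neighbour with less free base. In epsilon the ratio reads 0.149 at 4.00 min and 0.327 at 8.00 min. It climbs, so the unseen share follows the target rather than forming beside it. In delta it reads 0.860 at 60.0 min and 0.921 at 150 min, so there the climb has slowed. The last epsilon reading came earlier than that delta reading at 60.0 min. The two runs differ in free base as well, but the ratio climbs within epsilon, so I read epsilon as still under kinetic control and late delta as near thermodynamic control between target and the unseen share.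

I take the held ratio for a balance, and you get two rules from it. In delta at this temperature, the reacted part of the charge ends as target in the share 52.1%, so using up the remaining electrophile would add 7.9 percentage points. If the ratio is a balance, taking out target makes the unseen share flow back, and 2.5 h is longer than delta took to come near its ratio. So I reckon east at 63.3% before any fresh reaction, a gain of 19 points, which is more than that addition. I therefore say east, with about 44.2% now and north below 52.1%. South-east stays a guess.

The forecast gives 44.6% now, north-west as best, 52.5% after north and 47.5% after east, holding that “East only removes target from a stalled flask”. There we differ.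

The flask gives 44.4%, best east at 21 points further target, 47.7% after north and 65.5% after east.

    electrophile + nucleophile → acid set free + target (k = 0.0815 M⁻¹ s⁻¹, Ea = 57.0 kJ mol⁻¹)
    nucleophile + acid set free ⇌ protonated nucleophile, settled at all times (K = 2.98 × 10⁵ M⁻¹, ΔH = −10.0 kJ mol⁻¹)
    2 nucleophile → homo dimer (k = 0.0138 M⁻¹ s⁻¹, Ea = 84.0 kJ mol⁻¹)
    acid set free + free base ⇌ salt of the base, settled at all times (K = 2.50 × 10⁵ M⁻¹, ΔH = −9.00 kJ mol⁻¹)
    target ⇌ isomer of the product (K = 0.910, k = 0.00116 s⁻¹, Ea = 109 kJ mol⁻¹, ΔH = −12.0 kJ mol⁻¹)
    (constants at 110 °C)

In the asked flask the unseen share is the isomer of the product, 40.1% at 150 min. Now carry the ratio to the neighbouring flask with 50 mM of electrophile, where 57.7% of the electrophile is left at 150 min. The reacted part, divided by one plus the ratio, gives 22.0% of target. That flask holds 22.2%.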